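Ring A is the cyclohexene (C1 methyl-bearing olefinic carbon, C2–C4, quaternary C5, C6; C7 is the exocyclic enol CH), ring B the seven-membered enol lactone. Ring B is opened to a C6-carbaldehyde (enal) and an aryl bromide, and the enal goes back to a ketone at C6. The route therefore rests on the benzylic quaternary C5 lying next to a C6 carbonyl: the retron of a pinacol shift. In the key step a racemic ditertiary diol, 1-(1-aryl-1-hydroxyethyl)cyclopentanol, ionises at the benzylic carbon under a chiral acid and a cyclopentane C–C bond migrates, which enlarges the carbocycle to ring A and sets C5 stereoconvergently. The thiazine dioxide is fused on last.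

Key step: step 4

Remark: 1-(1-hydroxycyclopentyl)ethan-1-one (5) is taken as a catalogue compound; which catalyst enantiomer gives (S)-9 in step 4 is settled in a trial run; the quinone carbons are called Q1 (carbonyl para to the lactone acyl carbon), Q2, Q3 (the two CH) and Q4 (carbonyl para to the carbon that bears C5).

Step 1
Reactants: 1 2,3-dibromonaphthalene
Product: 2 6,7-dibromonaphthalene-1,4-dione
Conditions: CrO3, AcOH/H2O, 20 to 60 °C
Reagents that add atoms: chromium trioxide, O=[Cr](=O)=O
Why: Chromium(VI) oxidation of a naphthalene to the 1,4-naphthoquinone takes place in the more electron-rich ring, and the two bromine atoms deactivate their own ring, so the unsubstituted ring should be oxidised.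

Step 2
Reactants: 2 6,7-dibromonaphthalene-1,4-dione
Product: 4 6,7-dibromo-1,4-dimethoxynaphthalene, via hydroquinone 3 (not isolated)
Conditions: Na2S2O4, Bu4NBr, THF/H2O, 20 °C; then KOH, Me2SO4, 20 °C
Reagents that add atoms: dimethyl sulfate, COS(=O)(=O)OC
Why: Reductive methylation: dithionite reduces the quinone to the hydroquinone, which is O-methylated twice under phase-transfer Williamson conditions before air can re-oxidise it.

Step 3
Reactants: 4 6,7-dibromo-1,4-dimethoxynaphthalene; 5 1-(1-hydroxycyclopentyl)ethan-1-one
Product: 8 rac-1-[1-(3-bromo-5,8-dimethoxynaphthalen-2-yl)-1-hydroxyethyl]cyclopentan-1-ol, via aryl Grignard 6 (not isolated), via magnesium alkoxide 7 (not isolated)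
Conditions: 4, i-PrMgCl·LiCl, THF, −15 °C; 5, i-PrMgCl, THF, −40 °C; mix, LaCl3·2LiCl, −20 to 0 °C; aq. NH4Cl
Reagents that add atoms: none
Why: Bromine–magnesium exchange on the 1,2-dibromoarene stops after one exchange and the ortho-bromoaryl Grignard reagent is stable below 0 °C, so its Grignard 1,2-addition to the ketone of the pre-formed α-alkoxide should give the ditertiary diol, whose benzylic stereocentre is formed as a racemate and is erased in step 4.

Step 4
Reactants: 8 rac-1-[1-(3-bromo-5,8-dimethoxynaphthalen-2-yl)-1-hydroxyethyl]cyclopentan-1-ol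
Product: 9 (S)-2-(3-bromo-5,8-dimethoxynaphthalen-2-yl)-2-methylcyclohexan-1-one
Conditions: chiral 3,3'-diaryl-BINOL N-triflyl phosphoramide (10 mol %), PhCF3, 5 Å MS, 0 to 25 °C
Reagents that add atoms: none
Why: The chiral N-triflyl phosphoramide protonates the benzylic tertiary hydroxyl of either enantiomer of 8 and water leaves, so both enantiomers give the same planar C5 cation (stabilised by the naphthalene ring and its 8-methoxy group) as a contact ion pair with the chiral phosphoramide anion, which is hydrogen-bonded to the remaining cyclopentanol OH. One of the two enantiotopic cyclopentane C–C bonds then shifts to C5 (1,2-alkyl shift) while the carbinol carbon becomes the C6 carbonyl, which enlarges the five-membered ring to the six-membered ring A in its final size. The closest known reaction type is the catalytic enantioselective pinacol rearrangement of ditertiary aryl diols to 2-alkyl-2-aryl cycloalkanones, here in its ring-enlarging form. No ring is closed by cyclisation: ring A arises by bond migration (five to six atoms), and the single new stereocentre C5 is controlled by the catalyst anion, which shields one face of the cation, so the step is stereoconvergent. The step needs ionisation at the benzylic and not at the cyclopentyl carbinol, which aryl stabilisation of the cation secures, and ring-bond migration instead of proton loss, which is secured because the carbinol carbon offers only its two ring CH2 groups for migration and any alkene or epoxide formed by a stray pathway re-enters the same cation under the acid.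

Step 5
Reactants: 9 (S)-2-(3-bromo-5,8-dimethoxynaphthalen-2-yl)-2-methylcyclohexan-1-one
Product: 11 (2S,6RS)-2-(3-bromo-5,8-dimethoxynaphthalen-2-yl)-2,6-dimethylcyclohexan-1-one, via lithium enolate 10 (not isolated)
Conditions: LDA, THF, −78 °C; then MeI, −78 to 0 °C
Reagents that add atoms: iodomethane, CI
Why: Enolate alkylation: C1 is the only enolisable position because C5 is quaternary, so methylation should be regiospecific, and the C1 epimer mixture is of no consequence because C1 becomes sp2 in step 6.

Step 6
Reactants: 11 (2S,6RS)-2-(3-bromo-5,8-dimethoxynaphthalen-2-yl)-2,6-dimethylcyclohexan-1-one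
Product: 13 (S)-6-(3-bromo-5,8-dimethoxynaphthalen-2-yl)-2,6-dimethylcyclohex-1-en-1-yl trifluoromethanesulfonate, via potassium enolate 12 (not isolated)
Conditions: KHMDS, THF, −78 to 0 °C; then PhNTf2, −78 to 20 °C
Reagents that add atoms: N-phenylbis(trifluoromethanesulfonimide), O=S(=O)(N(c1ccccc1)S(=O)(=O)C(F)(F)F)C(F)(F)F
Why: Enol triflate formation: O-sulfonylation of the only possible, tetrasubstituted enolate (as for 2,2,6-trisubstituted cyclohexanones) fixes the C6=C1 double bond and turns C6 into an electrophile.

Step 7
Reactants: 13 (S)-6-(3-bromo-5,8-dimethoxynaphthalen-2-yl)-2,6-dimethylcyclohex-1-en-1-yl trifluoromethanesulfonate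
Product: 14 (R)-6-(3-bromo-5,8-dimethoxynaphthalen-2-yl)-2,6-dimethylcyclohex-1-ene-1-carbaldehyde (same spatial arrangement at C5; the descriptor changes only through CIP priorities)
Conditions: Pd(PPh3)4 (5 mol %), LiCl, CO (3 atm), Bu3SnH (slow addition), THF, 60 °C
Reagents that add atoms: carbon monoxide, [C-]#[O+]
Why: Palladium-catalysed reductive carbonylation (formylation) of a vinyl triflate, by oxidative addition, CO insertion and hydride transfer from tin, should place the C7 aldehyde on C6, and the vinyl triflate should react ahead of the aryl bromide, which is shielded by the neighbouring quaternary carbon.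

Step 8
Reactants: 14 (R)-6-(3-bromo-5,8-dimethoxynaphthalen-2-yl)-2,6-dimethylcyclohex-1-ene-1-carbaldehyde
Product: 15 (S)-dimethoxy dienol lactone (the target skeleton with a 1,4-dimethoxynaphthalene in place of the thiazinoquinone)
Conditions: Pd(OAc)2 (5 mol %), Xantphos, CO (5 atm), Et3N, MeCN/toluene, 90 °C
Reagents that add atoms: carbon monoxide, [C-]#[O+]
Why: Palladium-catalysed carbonylative enol lactonisation: oxidative addition into the aryl bromide and CO insertion give an aroyl-palladium species that should be captured at oxygen by the dienol(ate) formed by γ-deprotonation of the enal at C2, which closes the seven-membered ring B and leaves the more substituted endocyclic C1=C2 diene.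

Step 9
Reactants: 15 (S)-dimethoxy dienol lactone
Product: 16 (S)-naphthoquinone dienol lactone
Conditions: (NH4)2Ce(NO3)6, MeCN/H2O, 0 °C
Reagents that add atoms: water, O
Why: Oxidative demethylation of the 1,4-dimethoxyarene with cerium(IV), in which water delivers the two carbonyl oxygens and the methoxy groups leave as methanol, is fast at 0 °C, so the dienol lactone should survive.

Step 10
Reactants: 16 (S)-naphthoquinone dienol lactone
Product: 18 target CNP0348176.1, via sulfonyl quinone 17 (not isolated)
Conditions: hypotaurine, MeCN/EtOH/pH 5.5 buffer, air, 25 °C; then NaHCO3 (pH 8), air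
Reagents that add atoms: hypotaurine, NCCS(=O)O
Why: Thiazinoquinone annulation with hypotaurine: at pH 5.5 only the sulfinate is nucleophilic and should add by conjugate addition at Q3, the position β to the more electron-poor Q1 carbonyl, air re-oxidation gives the sulfonyl quinone 17, and at pH 8 the free amine should close the thiazine ring by intramolecular conjugate addition at Q2 (6-endo-trig) followed by air oxidation.

Compound list
1 | 2,3-dibromonaphthalene | Brc1cc2ccccc2cc1Br | starting material
2 | 6,7-dibromonaphthalene-1,4-dione | O=C1C=CC(=O)c2cc(Br)c(Br)cc12 | intermediate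
3 | 6,7-dibromonaphthalene-1,4-diol (hydroquinone) | Oc1ccc(O)c2cc(Br)c(Br)cc12 | intermediate (not isolated)
4 | 6,7-dibromo-1,4-dimethoxynaphthalene | COc1ccc(OC)c2cc(Br)c(Br)cc12 | intermediate
5 | 1-(1-hydroxycyclopentyl)ethan-1-one | CC(=O)C1(O)CCCC1 | starting material
6 | (3-bromo-5,8-dimethoxynaphthalen-2-yl)magnesium chloride (aryl Grignard) | COc1ccc(OC)c2cc(Br)c([Mg]Cl)cc12 | intermediate (not isolated)
7 | chloromagnesium 1-acetylcyclopentan-1-olate (magnesium alkoxide) | CC(=O)C1(O[Mg]Cl)CCCC1 | intermediate (not isolated)
8 | rac-1-[1-(3-bromo-5,8-dimethoxynaphthalen-2-yl)-1-hydroxyethyl]cyclopentan-1-ol | CC(O)(c1cc2c(OC)ccc(OC)c2cc1Br)C1(O)CCCC1 | intermediate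
9 | (S)-2-(3-bromo-5,8-dimethoxynaphthalen-2-yl)-2-methylcyclohexan-1-one | O=C1CCCC[C@@]1(C)c1cc2c(OC)ccc(OC)c2cc1Br | intermediate
10 | lithium (S)-6-(3-bromo-5,8-dimethoxynaphthalen-2-yl)-6-methylcyclohex-1-en-1-olate (lithium enolate) | [Li]OC1=CCCC[C@@]1(C)c1cc2c(OC)ccc(OC)c2cc1Br | intermediate (not isolated)
11 | (2S,6RS)-2-(3-bromo-5,8-dimethoxynaphthalen-2-yl)-2,6-dimethylcyclohexan-1-one | CC1CCC[C@@](C)(c2cc3c(OC)ccc(OC)c3cc2Br)C1=O | intermediate
12 | potassium (S)-6-(3-bromo-5,8-dimethoxynaphthalen-2-yl)-2,6-dimethylcyclohex-1-en-1-olate (potassium enolate) | CC1=C(O[K])[C@](C)(c2cc3c(OC)ccc(OC)c3cc2Br)CCC1 | intermediate (not isolated)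
13 | (S)-6-(3-bromo-5,8-dimethoxynaphthalen-2-yl)-2,6-dimethylcyclohex-1-en-1-yl trifluoromethanesulfonate | CC1=C(OS(=O)(=O)C(F)(F)F)[C@](C)(c2cc3c(OC)ccc(OC)c3cc2Br)CCC1 | intermediate
14 | (R)-6-(3-bromo-5,8-dimethoxynaphthalen-2-yl)-2,6-dimethylcyclohex-1-ene-1-carbaldehyde | CC1=C(C=O)[C@](C)(c2cc3c(OC)ccc(OC)c3cc2Br)CCC1 | intermediate
15 | (S)-dimethoxy dienol lactone: 5,8-dimethoxynaphthalene fused at its 2,3-bond to the seven-membered enol lactone ring B (aryl–C(=O)–O–C7H=C6–C5), which shares C5–C6 with cyclohexene ring A (C1(Me)=C2H, quaternary C5 with methyl, S) | CC1=CCC[C@]2(C)C1=COC(=O)c1cc3c(OC)ccc(OC)c3cc12 | intermediate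
16 | (S)-naphthoquinone dienol lactone: as 15 with the dimethoxy ring oxidised to the 1,4-quinone (Q2 and Q3 both CH) | CC1=CCC[C@]2(C)C1=COC(=O)c1cc3c(cc12)C(=O)C=CC3=O | intermediate
17 | (S)-sulfonyl quinone: 16 carrying a 2-aminoethylsulfonyl group on Q3 | CC1=CCC[C@]2(C)C1=COC(=O)c1cc3c(cc12)C(=O)C=C(C3=O)S(=O)(=O)CCN | intermediate (not isolated)
18 | CNP0348176.1, (S)-configured thiazine-dioxide-fused quinone (N on Q2, SO2 on Q3) | CC1=CCC[C@]2(C)C1=COC(=O)c1cc3c(cc12)C(=O)C1=C(C3=O)S(=O)(=O)CCN1 | target

Total step count: 10
Longest linear sequence: 10 steps (1 to 18); 5 enters at step 3.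

Steps most likely to fail

Step 4. The ortho-bromine may twist the naphthalene out of conjugation with the cationic centre, so that ionisation stalls or the ion pair loosens and enantiocontrol erodes. The fallback sets out from 8 and gives up asymmetric induction. BF3·OEt2 (CH2Cl2, −20 °C) promotes the same ring-enlarging pinacol shift and should give racemic 2-(3-bromo-5,8-dimethoxynaphthalen-2-yl)-2-methylcyclohexan-1-one F1. Preparative chiral SFC then separates (S)-9, where the route is rejoined, from the (R)-ketone F2, which is set aside.

Step 8. Capture of the aroyl-palladium at oxygen may lose out to C-acylation or carbopalladation of the tetrasubstituted enal. Dienolisation may also run toward the C1 methyl group and give the exocyclic diene, and the seven-membered closure may be slow. The fallback sets out from 14 and separates carbonylation from ring closure. Hydroxycarbonylation (Pd(OAc)2, Xantphos, CO, H2O, Et3N, dioxane, 90 °C), in which water intercepts the aroyl-palladium, should give the enal acid F3. Heating with Ac2O/NaOAc (90 °C) forms the mixed acetic anhydride F4, which acylates the dienol oxygen under equilibrating conditions and comes back to the route at 15.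

Step 10. The amine may compete with the sulfinate as the first nucleophile, which would invert the placement of N and S, and re-oxidation of the intermediate hydroquinones may be incomplete. The fallback sets out from 16 and uses a reagent that can add only through sulfur. Sodium 2-[(tert-butoxycarbonyl)amino]ethane-1-sulfinate (AcOH, MeCN/H2O, 20 °C) should give the Boc-protected sulfonyl hydroquinone F5, which air oxidises to the Boc-protected sulfonyl quinone F6; a minor regioisomer can be removed at this stage. TFA (CH2Cl2, 0 °C) then removes the Boc group and gives 17 as its trifluoroacetate, where the route is rejoined (NaHCO3, air, to 18).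

Further compounds
F1 | step 4 | rac-2-(3-bromo-5,8-dimethoxynaphthalen-2-yl)-2-methylcyclohexan-1-one | O=C1CCCCC1(C)c1cc2c(OC)ccc(OC)c2cc1Br
F2 | step 4 | (R)-2-(3-bromo-5,8-dimethoxynaphthalen-2-yl)-2-methylcyclohexan-1-one | O=C1CCCC[C@]1(C)c1cc2c(OC)ccc(OC)c2cc1Br
F3 | step 8 | (S)-3-(2-formyl-1,3-dimethylcyclohex-2-en-1-yl)-5,8-dimethoxynaphthalene-2-carboxylic acid (enal acid) | CC1=C(C=O)[C@](C)(c2cc3c(OC)ccc(OC)c3cc2C(=O)O)CCC1
F4 | step 8 | mixed acetic anhydride of F3 | CC1=C(C=O)[C@](C)(c2cc3c(OC)ccc(OC)c3cc2C(=O)OC(C)=O)CCC1
F5 | step 10 | Boc-protected sulfonyl hydroquinone (2-(Boc-amino)ethylsulfonyl group on Q3 of the 1,4-dihydroxynaphthalene) | CC1=CCC[C@]2(C)C1=COC(=O)c1cc3c(cc12)c(O)cc(c3O)S(=O)(=O)CCNC(=O)OC(C)(C)C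
F6 | step 10 | Boc-protected sulfonyl quinone (N-Boc derivative of 17) | CC1=CCC[C@]2(C)C1=COC(=O)c1cc3c(cc12)C(=O)C=C(C3=O)S(=O)(=O)CCNC(=O)OC(C)(C)C
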